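All runs are simulated for an exercise; scatter was added.

Read J first.

| flask | J | X | remark | time | volume of the second phase over the first |
|---|---|---|---|---|---|
| birch | 0.14 M | 0.10 M | run made earlier |  |  |
| ash | 0.22 M | 0.10 M | run made earlier |  |  |
| flask | 0.10 M | 0.100 M |  | 6.0 min | 0.50 |

- birch (time / min: Z / %, J / %): 1.33: 4.2, 95.7; 2.50: 8.3, 91.1; 4.00: 11.7, 86.6; 5.00: 12.7, 85.9
- ash (time / min: Z / %, J / %): 0.667: 1.4, 98.0; 1.50: 4.8, 95.4; 3.00: 8.8, 90.7; 5.00: 11.3, 87.3

(standard deviation of a reading: 0.5 percentage points)

- in the second phase: X; everything else is in the first
- charges count per volume of the first phase; a concentration in a rate is the amount of a species over the volume of its own phase; every rate counts per litre of the first phase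
- the analysis behind the earlier runs scatters by 0.5 percentage points, standard deviation
- what may be going on: Q <-> X; J + Q -> Z; Q + Z -> D; Q + Z -> L; Q -> G
- the earlier runs hold the two phases in the same ratio of volumes as the flask asked about

1. amount of Z at 6.0 min, in percent of the J charged
2. the change that raises the amount of Z at 6.0 min, in percent of the J charged most ("none" if none brings more than 2 percentage points) (beta / zeta / none)
3. amount of Z at 6.0 min, in percent of the J charged, after zeta

Birch and ash charge 0.14 M and 0.22 M of J, yet at 5.00 min they keep 85.9 % and 87.3 % of it. So treat J as pseudo-first-order and take ln(charge over J left) as the exposure of a flask. Birch is nearer this flask in J, so read birch. Up to 2.50 min it gives 0.0373 min⁻¹, the early exposure rate, which is exposure gained per minute. From there to 5.00 min it gains 0.0235 min⁻¹, slower than the early rate, so the exposure is heading for an end value.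

Carry that later rate to 6.0 min: this flask reaches exposure 0.175, so it loses 16.1 % of its J. Birch turned a share 0.901 of lost J into standing Z, so I expect Z near 14.5 %. Doubling X should about double the exposure, so this flask should lose 29.6 % of its J. The share may fall as Z builds, so I give no Z for beta, but a gain of 2 percentage points needs a share of 0.148 of the extra loss. So choose beta. The runs do not vary transfer, so I give zeta no figure of my own.

The forecast says 14.2 %, beta, and 16 % after zeta: “Doubling transfer helps only if transfer is limiting”.

The flask gives 14.3 %, with beta adding 9 points and zeta 0.87 points, and 15.2 % after zeta.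

    Q ⇌ X, rate k1*([Q] - [X]/K1) per volume of the first phase (partition coefficient = 0.860, kL = 0.00460 s⁻¹)
    J + Q → Z (k = 0.0260 M⁻¹ s⁻¹)
    Q + Z → D (k = 0.0100 M⁻¹ s⁻¹)
    Q + Z → L (k = 0.0250 M⁻¹ s⁻¹)
    Q → G (k = 0.00990 s⁻¹)

The forecast would be wrong if a run of this flask read Z as this flask does with X at 0.0598 M or 0.149 M, 5 points away. Use the early rate on the end: J in this flask stands at 81.3 % after 60.0 min, an exposure of 0.207, which the early rate reaches in 5.55 min. That time lies near 6.0 min, and Z in this flask ends at 16.2 %.

For the same flask left until 1.5 min, the early rate gives exposure 0.0559, so Z near 4.90 %. The computed flask holds 4.97 % at that time.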